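## Retrosynthetic overview
1. Target 8 ⇒ break the ring bond O–C5 (ring-closing allylic C–H etherification) ⇒ acyclic (2S,3R)-diol 6. The oxolane ring is made last.
2. Diol 6 ⇒ break C3–OH (hydrolysis with inversion at C3) ⇒ (2S,3S)-epoxy ether 5.
3. Epoxy ether 5 ⇒ break ArO–C1 (Mitsunobu) ⇒ isofraxidin 3 (both coumarin rings bought intact) + (2S,3S)-epoxygeraniol 2.
4. Epoxide 2 ⇒ Sharpless epoxidation ⇒ geraniol 1, which supplies all ten side-chain carbons.
5. Ring order: coumarin (purchased), then oxirane (made in step 1, opened in step 3), then oxolane (step 4). Every bond made is a C–O bond.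

Assumption: isofraxidin (7-hydroxy-6,8-dimethoxycoumarin, CAS 486-21-5) is bought as a bulk plant-derived chemical; geraniol, the tartrates and NFSI are commodity reagents.

## Route

Step 1
Reactants: 1 geraniol
Product: 2 (2S,3S)-2,3-epoxygeraniol
Conditions: Ti(OiPr)4 (5 mol %), L-(+)-DET (7 mol %), TBHP (1.5 equiv, in decane), 4 Å MS, CH2Cl2, −20 °C
Reagents that add atoms: tert-butyl hydroperoxide, CC(C)(C)OO
Why: Sharpless asymmetric epoxidation: the titanium tartrate binds the allylic hydroxyl, so only the 2,3-alkene reacts and the 6,7-alkene is untouched, and L-(+)-DET delivers oxygen to the face that gives the (2S,3S)-epoxide in about 95 % ee, which fixes C2 of the target and sets C3 in the form that step 3 inverts.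

Step 2
Reactants: 2 (2S,3S)-2,3-epoxygeraniol; 3 isofraxidin
Product: 5 (2S,3S)-2,3-epoxygeranyl ether of isofraxidin, via alkoxyphosphonium salt 4 (not isolated)
Conditions: PPh3 (1.3 equiv), DIAD (1.3 equiv), THF, 0 °C to rt
Reagents that add atoms: none
Why: Mitsunobu etherification: the acidic phenol (pKa about 8) protonates the betaine and its phenoxide displaces Ph3PO from primary C1 by SN2, so neither epoxide stereocentre is touched and the near-neutral medium spares the oxirane and the lactone.

Step 3
Reactants: 5 (2S,3S)-2,3-epoxygeranyl ether of isofraxidin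
Product: 6 7-{[(2S,3R)-2,3-dihydroxy-3,7-dimethyloct-6-en-1-yl]oxy}-6,8-dimethoxycoumarin
Conditions: HClO4 (cat., aq.), THF/H2O 3:1, 0 °C to rt
Reagents that add atoms: water, O
Why: Acid-catalysed epoxide hydrolysis (borderline SN2): positive charge builds only at tertiary C3, away from the electron-withdrawing aryloxymethyl group, so water attacks C3 from the back with inversion (3S to 3R) while the C2–O bond is kept (2S), giving the anti diol whose CH2OAr and C3-OH end up trans on the later ring.

Step 4
Reactants: 6 (2S,3R)-diol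
Product: 8 7-{[(2S,3R,5R)-3-hydroxy-3-methyl-5-(2-methylprop-1-en-1-yl)oxolan-2-yl]methoxy}-6,8-dimethoxycoumarin (target), via allyl radical 7 (not isolated)
Conditions: Cu(MeCN)4PF6 (10 mol %), 2,2'-isopropylidenebis(4,4-dimethyl-2-oxazoline) (12 mol %), NFSI (1.2 equiv), Li2CO3 (2 equiv), PhCl, 25 °C, Ar, dark
Reagents that add atoms: none
Why: Proposed new method: a radical-relay ring-closing allylic C–H etherification, in which monovalent copper reduces NFSI to a divalent copper fluoride carrying the sulfonimidyl radical, the C2 hydroxyl exchanges for fluoride (driven by LiF formation), and the copper-bound N-radical abstracts the nearby and weakest hydrogen, the secondary allylic C5–H, which gives the most substituted allyl radical 7 (electrophilic palladation would take a methyl C–H instead); the tethered divalent copper alkoxide then captures the radical at its less hindered terminus C5, and C–O reductive elimination from the six-membered trivalent-copper ring closes the oxolane; the chair of that ring with CH2OAr, C3-OH and isobutenyl equatorial and only the C3 methyl axial delivers (5R), trans to CH2OAr and cis to OH, whereas the (5S) product needs either an axial CH2OAr pressed against the ligand or a 1,3-diaxial methyl/isobutenyl clash; the closest known reaction types are copper/NFSI radical-relay benzylic C–H etherification with alcohols, copper/NFSI allylic C–H cyanation and the Kharasch–Sosnovsky allylic oxidation, none of which has been shown for ring-closing etherification at the CH2 of a prenyl-type trisubstituted alkene.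

## Compound list
1 | geraniol, (2E)-3,7-dimethylocta-2,6-dien-1-ol | CC(C)=CCC/C(C)=C/CO | starting material
2 | (2S,3S)-2,3-epoxygeraniol, [(2S,3S)-3-methyl-3-(4-methylpent-3-en-1-yl)oxiran-2-yl]methanol | OC[C@@H]1O[C@@]1(C)CCC=C(C)C | intermediate
3 | isofraxidin, 7-hydroxy-6,8-dimethoxy-2H-chromen-2-one | COc1cc2ccc(=O)oc2c(OC)c1O | starting material
4 | {[(2S,3S)-3-methyl-3-(4-methylpent-3-en-1-yl)oxiran-2-yl]methoxy}triphenylphosphonium 6,8-dimethoxy-2-oxochromen-7-olate (not isolated) | c1ccccc1[P+](c1ccccc1)(c1ccccc1)OC[C@@H]1O[C@@]1(C)CCC=C(C)C.COc1cc2ccc(=O)oc2c(OC)c1[O-] | intermediate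
5 | 7-{[(2S,3S)-3-methyl-3-(4-methylpent-3-en-1-yl)oxiran-2-yl]methoxy}-6,8-dimethoxy-2H-chromen-2-one | COc1cc2ccc(=O)oc2c(OC)c1OC[C@@H]1O[C@@]1(C)CCC=C(C)C | intermediate
6 | 7-{[(2S,3R)-2,3-dihydroxy-3,7-dimethyloct-6-en-1-yl]oxy}-6,8-dimethoxy-2H-chromen-2-one | COc1cc2ccc(=O)oc2c(OC)c1OC[C@H](O)[C@](C)(O)CCC=C(C)C | intermediate
7 | C5/C7-delocalised allyl radical of 6, drawn with the spin at C5 (not isolated) | COc1cc2ccc(=O)oc2c(OC)c1OC[C@H](O)[C@](C)(O)C[CH]C=C(C)C | intermediate
8 | 7-{[(2S,3R,5R)-3-hydroxy-3-methyl-5-(2-methylprop-1-en-1-yl)oxolan-2-yl]methoxy}-6,8-dimethoxy-2H-chromen-2-one (CNP0086110.2) | COc1cc2ccc(=O)oc2c(OC)c1OC[C@@H]1O[C@@H](C=C(C)C)C[C@@]1(C)O | target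

## Totals
- Total step count: 4.
- Longest linear sequence: 4 (1 → 2 → 5 → 6 → 8).

## Steps most likely to fail

**Step 4 (the proposed new step).**
- Hydrogen abstraction at the two allylic methyls would give the wrong allyl radical.
- The new, doubly activated C5–H of 8 could be oxidised further, which is why NFSI is kept near one equivalent.
- The N-radical could add to the alkene or to the electron-rich arene.
- An outer-sphere cationic closure would erode the C5 selectivity.

Fallback with known chemistry, setting out from 6 and coming back at 8. Dye-sensitised photooxygenation of 6 (O2, tetraphenylporphyrin, visible light, CH2Cl2, 0 °C) is a Schenck ene reaction that touches only the trisubstituted alkene. It gives the tertiary allylic hydroperoxide F1 and about an equal amount of the secondary hydroperoxide regioisomer F2. PPh3 added to the same flask reduces these to the (5E)-2,3,7-triol F3 and the 2,3,6-triol F4, which chromatography separates. Camphorsulfonic acid (5 mol %) in CH2Cl2 at 0 °C then ionises the tertiary allylic alcohol of F3, and the C2 hydroxyl closes on C5 of the allyl cation. This is the acid cyclisation used for rose oxide. It gives 8 together with the C5 epimer F5. The epimers are separated by chromatography, and F5 is recycled by re-exposure to the acid, which re-opens the allylic ether.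

**Step 3.**
- Partial SN1 character at tertiary C3 would leak some syn diol.
- The protonated epoxide could rearrange to a ketone (Meinwald-type).

Fallback that avoids any substitution at the tertiary carbon, setting out from 1 and coming back at 6. Geraniol is epoxidised with the antipodal tartrate (Ti(OiPr)4, D-(−)-DET, TBHP, 4 Å MS, CH2Cl2, −20 °C) to (2R,3R)-2,3-epoxygeraniol F6. Hot aqueous NaOH/t-BuOH then brings about Payne rearrangement and hydroxide opening of the terminal epoxide; direct attack at C2 would give the same product. This inverts secondary C2 by clean SN2 and keeps the C3–O bond, giving (2S,3R)-3,7-dimethyloct-6-ene-1,2,3-triol F7. A Mitsunobu reaction with 3 (PPh3, DIAD, THF, 0 °C), selective for the primary hydroxyl, gives 6.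

**Step 2.**
- The phenoxide of 3 carries two ortho methoxy groups, so the SN2 step may be slow and the hydrazide may be alkylated instead.
- Ph3PO removal can be tedious.

Fallback that replaces the redox condensation by a sulfonate alkylation, setting out from 2 and coming back at 5. TsCl, Et3N and catalytic DMAP in CH2Cl2 at 0 °C give the (2S,3S)-epoxygeranyl tosylate F8. The caesium phenoxide of 3 (Cs2CO3, DMF, rt to 50 °C) displaces the tosylate at C1 with the oxirane intact, giving 5.

Recrystallising 5 or 6 can raise the roughly 95 % ee inherited from step 1.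

## Further compounds
F1 | step 4 | 7-{[(2S,3R,5E)-7-hydroperoxy-2,3-dihydroxy-3,7-dimethyloct-5-en-1-yl]oxy}-6,8-dimethoxycoumarin | COc1cc2ccc(=O)oc2c(OC)c1OC[C@H](O)[C@](C)(O)C/C=C/C(C)(C)OO
F2 | step 4 | 7-{[(2S,3R)-6-hydroperoxy-2,3-dihydroxy-3,7-dimethyloct-7-en-1-yl]oxy}-6,8-dimethoxycoumarin (both C6 epimers) | COc1cc2ccc(=O)oc2c(OC)c1OC[C@H](O)[C@](C)(O)CCC(OO)C(C)=C
F3 | step 4 | 7-{[(2S,3R,5E)-2,3,7-trihydroxy-3,7-dimethyloct-5-en-1-yl]oxy}-6,8-dimethoxycoumarin | COc1cc2ccc(=O)oc2c(OC)c1OC[C@H](O)[C@](C)(O)C/C=C/C(C)(C)O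
F4 | step 4 | 7-{[(2S,3R)-2,3,6-trihydroxy-3,7-dimethyloct-7-en-1-yl]oxy}-6,8-dimethoxycoumarin (both C6 epimers) | COc1cc2ccc(=O)oc2c(OC)c1OC[C@H](O)[C@](C)(O)CCC(O)C(C)=C
F5 | step 4 | 7-{[(2S,3R,5S)-3-hydroxy-3-methyl-5-(2-methylprop-1-en-1-yl)oxolan-2-yl]methoxy}-6,8-dimethoxycoumarin (C5 epimer of 8) | COc1cc2ccc(=O)oc2c(OC)c1OC[C@@H]1O[C@H](C=C(C)C)C[C@@]1(C)O
F6 | step 3 | (2R,3R)-2,3-epoxygeraniol | OC[C@H]1O[C@]1(C)CCC=C(C)C
F7 | step 3 | (2S,3R)-3,7-dimethyloct-6-ene-1,2,3-triol | OC[C@H](O)[C@](C)(O)CCC=C(C)C
F8 | step 2 | [(2S,3S)-3-methyl-3-(4-methylpent-3-en-1-yl)oxiran-2-yl]methyl 4-methylbenzenesulfonate | Cc1ccc(cc1)S(=O)(=O)OC[C@@H]1O[C@@]1(C)CCC=C(C)C
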